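Rings C and D are removed together by cutting C9–C11 and C8–C15. The feature exploited is this: the lactone carbonyl C7 of ring B makes C9 an acceptor and C8 a latent enolate carbon. Their neighbours C11 (ring C) and C15 (ring D) are both oxygenated, so both can start as carbonyl carbons. The precursor is the C8=C9 unsaturated spirolactone on ring A. At C8 it carries a CH2 group (C14) bound to the central carbon (C13) of a glutaraldehyde unit. Two electrons from samarium should join one formyl carbon to C9 and let the derived enolate capture the other. One operation then gives the bicyclo[3.2.1]octane, two C–C bonds and five stereocentres.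

Key step: step 18

Remark 1: ent-kaurane numbering is used throughout; α is the ring A face that carries C20, C19 and C6, and β is the face that carries C9, H5 and O1.
Remark 2 (assumption): the sense of induction in step 2 is taken from the formyl C–H···O binding model for α-substituted enals; if the antipode of 4 formed, the catalyst from (R)-diphenylprolinol would be used.
Remark 3 (assumption): lactols 7 and 35 equilibrate at C6 and are drawn as exo anomers; 22 to 24 are C8 epimer pairs and both epimers serve.
Remark 4: the two formyl arms of 27 are constitutionally equal but diastereotopic, so C13 needs control; step 18 deals with this.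

Step 1
Reactants: 1 but-3-en-2-one
Product: 2 2-(triisopropylsilyloxy)buta-1,3-diene
Conditions: i-Pr3SiOTf, Et3N, CH2Cl2, 0 °C
Reagents that add atoms: triisopropylsilyl triflate, CC(C)[Si](C(C)C)(C(C)C)OS(=O)(=O)C(F)(F)F
Why: Silyl enol ether formation by soft enolisation of the methyl ketone should give the 2-silyloxydiene, and the bulky silyl group is chosen so that the enol ether outlasts the acidic cycloaddition catalyst and the hydride steps that follow.

Step 2
Reactants: 2 2-(triisopropylsilyloxy)buta-1,3-diene; 3 ethyl (E)-3-methyl-4-oxobut-2-enoate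
Product: 4 ethyl (1R,6R)-6-formyl-6-methyl-3-(triisopropylsilyloxy)cyclohex-3-ene-1-carboxylate
Conditions: (S)-3,3-diphenyl-1-(2-methylphenyl)tetrahydro-1H,3H-pyrrolo[1,2-c][1,3,2]oxazaborole and HN(SO2CF3)2 (15 mol % each), CH2Cl2, −78 °C
Reagents that add atoms: none
Why: Catalytic enantioselective Diels–Alder reaction of an α-methyl enal held on a cationic oxazaborolidine, in which the nucleophilic CH2 terminus of 2 (future C10) bonds to the carbon β to the formyl group (C5), the silyloxy carbon ends para to C4, the E geometry of 3 is carried into the trans adduct, and shielding of one enal face sets the quaternary centre C4.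

Step 3
Reactants: 4 Diels–Alder adduct
Product: 6 (3aR,7aS)-3a-methyl-6-(triisopropylsilyloxy)-3a,4,7,7a-tetrahydro-2-benzofuran-1(3H)-one (cis-fused), via hydroxy ester 5 (not isolated)
Conditions: NaBH4, EtOH, −20 °C; then NaOEt (0.3 equiv), EtOH, 40 °C
Reagents that add atoms: none
Why: Chemoselective borohydride reduction of the aldehyde followed by ethoxide-mediated epimerisation at C5 (α to the ester) and lactonisation should drain the trans hydroxy ester into the more stable cis-fused γ-lactone, so that C5 is set under thermodynamic control from C4.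

Step 4
Reactants: 6 cis-fused lactone
Product: 7 (1S,3aR,7aS)-3a-methyl-6-(triisopropylsilyloxy)-1,3,3a,4,7,7a-hexahydro-2-benzofuran-1-ol
Conditions: i-Bu2AlH (1.1 equiv), CH2Cl2, −78 °C; aq. potassium sodium tartrate
Reagents that add atoms: none
Why: Partial reduction of a γ-lactone to the lactol at low temperature, made chemoselective by keeping the C1 ketone masked as its silyl enol ether.

Step 5
Reactants: 7 lactol
Product: 8 (1S,3aR,7aS)-1-methoxy-3a-methyl-6-(triisopropylsilyloxy)-1,3,3a,4,7,7a-hexahydro-2-benzofuran
Conditions: PPTS (10 mol %), MeOH, 0 °C to rt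
Reagents that add atoms: methanol, CO
Why: Acid-catalysed acetalisation under equilibrium control should put the methoxy group on the convex face, anti to the C5–C10 bond, while the hindered silyl enol ether tolerates the weak acid.

Step 6
Reactants: 8 methyl acetal
Product: 9 (1S,3aR,7aS)-1-methoxy-3a-methyl-3,3a,7,7a-tetrahydro-2-benzofuran-6(1H)-one (ring A enone, C1 ketone, C2=C3)
Conditions: Pd(OAc)2 (1.05 equiv), MeCN, 40 °C
Reagents that add atoms: none
Why: Saegusa–Ito oxidation turns the regiodefined C1=C2 enol ether into the C2=C3 enone, which leaves C10 as the only enolisable carbon next to the C1 ketone.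

Step 7
Reactants: 9 ring A enone
Product: 10 C10 hydroxymethylene derivative of enone 9 (enol form of the β-keto aldehyde, new carbon is C20)
Conditions: LiN(i-Pr)2, THF, −78 °C; HCO2CH2CF3; AcOH quench
Reagents that add atoms: 2,2,2-trifluoroethyl formate, O=COCC(F)(F)F
Why: Crossed Claisen formylation of the kinetic cross-conjugated enolate brings in C20 at the aldehyde level and gives the stable hydrogen-bonded enol.

Step 8
Reactants: 10 hydroxymethylene enone; 11 methyl acrylate
Product: 12 C10-quaternary keto aldehyde (10S): enone 9 bearing at C10 an α formyl group (C20) and a β CH2CH2CO2Me chain (C9, C8, C7)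
Conditions: DBU (0.2 equiv), MeCN, 0 °C to rt
Reagents that add atoms: none
Why: Base-catalysed Michael addition of the β-keto aldehyde, in which allylic strain with the exocyclic C20 pushes C6 pseudoaxial so that the acrylate should approach C10 from the convex β face, anti to C6, and set the quaternary centre with C9 β and C20 α.

Step 9
Reactants: 12 keto aldehyde
Product: 14 C1,C20 diol (1R, O1 β, allylic alcohol), via hydroxy enone 13 (not isolated)
Conditions: Me4NBH(OAc)3 (8 equiv), MeCN–AcOH, −30 to 0 °C
Reagents that add atoms: none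
Why: Triacetoxyborohydride reduces the aldehyde first and the boron-bound C20 alkoxide of 13 then delivers hydride to the C1 carbonyl from the α face (Evans–Saksena hydroxyl-directed 1,2-reduction), which should give the C1 alcohol anti to C20 and cis to C9.

Step 10
Reactants: 14 diol
Product: 15 C1,C20 bis(tert-butyldimethylsilyl) ether
Conditions: t-BuMe2SiOTf (3 equiv), 2,6-lutidine, CH2Cl2, −78 to 0 °C
Reagents that add atoms: tert-butyldimethylsilyl triflate, CC(C)(C)[Si](C)(C)OS(=O)(=O)C(F)(F)F
Why: Exhaustive silylation with the silyl triflate caps the hindered C1 hydroxyl before any lactonisation, which excludes closure of the competing 1,7-lactone.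

Step 11
Reactants: 15 bis-silyl ether
Product: 16 2,3-dihydro bis-silyl ether (saturated ring A)
Conditions: H2 (1 atm), Pd/C, EtOAc, rt
Reagents that add atoms: none
Why: Heterogeneous catalytic hydrogenation removes the C2=C3 alkene, the only reducible group, and creates no stereocentre.

Step 12
Reactants: 16 saturated bis-silyl ether
Product: 18 saturated 7,20-spirolactone with C1 β silyl ether and C6 exo methyl acetal, via hydroxy ester 17 (not isolated)
Conditions: camphorsulfonic acid (10 mol %), MeOH–CH2Cl2, 0 °C; then solvent change to toluene, 60 °C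
Reagents that add atoms: none
Why: Acid-catalysed methanolysis cleaves the primary silyl ether much faster than the hindered secondary one, and the freed C20 hydroxyl should then lactonise onto the C7 ester, helped by the gem-dialkyl effect of C10, while methanol keeps the methyl acetal intact.

Step 13
Reactants: 19 cyclopent-3-ene-1-carboxylic acid
Product: 20 cyclopent-3-en-1-ylmethanol
Conditions: LiAlH4, Et2O, 0 °C to rt
Reagents that add atoms: none
Why: Standard hydride reduction of a carboxylic acid to the primary alcohol, which leaves the isolated alkene untouched.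

Step 14
Reactants: 20 cyclopent-3-en-1-ylmethanol
Product: 21 4-(iodomethyl)cyclopent-1-ene
Conditions: I2, PPh3, imidazole, CH2Cl2, 0 °C
Reagents that add atoms: iodine, II
Why: Appel-type iodination converts the primary alcohol into the iodide by SN2 displacement of the oxyphosphonium ion.

Step 15
Reactants: 18 spirolactone; 21 4-(iodomethyl)cyclopent-1-ene
Product: 22 C8-(cyclopent-3-en-1-ylmethyl) spirolactone (C8 epimers)
Conditions: LiN(i-Pr)2, THF–DMPU, −78 to −20 °C
Reagents that add atoms: none
Why: Alkylation of the lactone lithium enolate with the primary iodide attaches C14 to C8, the cyclopentene being a compact latent form of the two equal formyl arms, and the new C8 centre is irrelevant because it becomes sp2 in the next step.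

Step 16
Reactants: 22 alkylated spirolactone
Product: 25 C8=C9 unsaturated spirolactone bearing the cyclopent-3-en-1-ylmethyl group at C8, via selenide 23 (not isolated), via selenoxide 24 (not isolated)
Conditions: KN(SiMe3)2, THF, −78 °C; PhSeBr; then m-CPBA (1.0 equiv), pyridine, CH2Cl2, −78 °C to rt
Reagents that add atoms: none
Why: α-Selenenylation of the tertiary lactone enolate and selenoxide syn-elimination should install the conjugated endocyclic C8=C9 alkene, the selenide being oxidised at −78 °C far faster than the cyclopentene.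

Step 17
Reactants: 25 unsaturated spirolactone
Product: 27 dialdehyde: C8=C9 unsaturated spirolactone with a 2-(2-oxoethyl)-4-oxobutyl chain at C8, via ozonide 26 (not isolated)
Conditions: O3, CH2Cl2, −78 °C, stopped when 25 is consumed; PPh3, −78 °C to rt
Reagents that add atoms: ozone, [O-][O+]=O
Why: Ozonolysis with reductive work-up cleaves the electron-rich cyclopentene in preference to the electron-poor trisubstituted C8=C9 alkene and unveils both formyl groups at once, the sensitive dialdehyde being used directly.

Step 18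
Reactants: 27 dialdehyde
Product: 29 bicyclo[3.2.1]octane 11,15-diol lactone (8S,9S,11R,13S,15S), via samarium enolate 28 (not isolated)
Conditions: SmI2 (2.5 equiv), LiBr (excess), t-BuOH (1 equiv), THF, −78 °C; aqueous work-up
Reagents that add atoms: none
Why: Samarium dibromide made in the flask gives one electron to either formyl group, the nucleophilic ketyl adds to the electron-poor C9 of the unsaturated lactone (C9–C11), a second electron turns the C8 radical into the trivalent samarium enolate 28, and this adds to the remaining formyl group (C8–C15). The closest known reaction type is the samarium-mediated ketyl–olefin cyclisation and aldol cascade of dialdehydes that carry an α,β-unsaturated ester or lactone. Ring C closes 6-endo-trig (5-exo attack would have to hit the fully substituted, polarity-mismatched C8) and ring D closes 5-(enolexo)-exo-trig. C9 is set by attack on the lactone face flanked by C1, because on the other face the acetal carbon C6 on C5 lies gauche to C9 over the alkene whereas C1 offers only H1 there, C11 follows from a chair-like transition state in which H11 and not the samarium-bound oxygen faces the C1 silyl ether, and C13 follows from reaction of the diastereotopic arm that leaves the other arm equatorial and trans to C10. That spectator arm can reach only the enolate face syn to H9, which fixes C8, and chelation of samarium to the lactone oxygen should place O15 syn to C7 (this centre is erased in step 19). The selectivity needed is conjugate addition over pinacol coupling of the 1,5-dialdehyde and over early protonation of the enolate, and it rests on the polarity match and six-atom reach of C9, on halide-saturated samarium that binds a second carbonyl poorly, and on a single equivalent of t-BuOH at −78 °C.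

Step 19
Reactants: 29 11,15-diol
Product: 30 11-hydroxy 15-ketone
Conditions: Dess–Martin periodinane (1.05 equiv), CH2Cl2, 0 °C
Reagents that add atoms: none
Why: Dess–Martin oxidation with one equivalent should take the exposed cyclopentanol at C15, because the C11 carbinol is buried in the cleft between ring C and the C1 silyl ether.

Step 20
Reactants: 30 hydroxy ketone
Product: 31 1,11-bis(tert-butyldimethylsilyl) ether 15-ketone
Conditions: t-BuMe2SiOTf, 2,6-lutidine, CH2Cl2, −78 to 0 °C
Reagents that add atoms: tert-butyldimethylsilyl triflate, CC(C)(C)[Si](C)(C)OS(=O)(=O)C(F)(F)F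
Why: Silylation with the reactive silyl triflate protects the hindered C11 hydroxyl so that it cannot be deprotonated in step 21 or acetylated in step 23.

Step 21
Reactants: 31 bis-silyl ketone
Product: 34 16-methylene 15-ketone (exocyclic enone), via Mannich base 32 (not isolated), via methiodide 33 (not isolated)
Conditions: LiN(SiMe3)2, THF, −78 °C; CH2=NMe2+ I−, −78 °C to rt; MeI, CH2Cl2, rt; sat. aq. NaHCO3
Reagents that add atoms: Eschenmoser salt (N,N-dimethylmethyleneiminium iodide), C=[N+](C)C.[I-]
Why: Eschenmoser methylenation, that is Mannich reaction of the only possible enolate (C15/C16, since C8 is quaternary), N-methylation and Hofmann-type β-elimination, should add C17 as the exocyclic methylene group.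

Step 22
Reactants: 34 enone methyl acetal
Product: 35 C6 lactol (exo anomer drawn)
Conditions: 0.5 M aq. HCl, THF, rt
Reagents that add atoms: water, O
Why: Mild aqueous acid hydrolysis of the tetrahydrofuranyl methyl acetal, which ionises far more readily than the two hindered secondary silyl ethers are cleaved, should give the lactol.

Step 23
Reactants: 35 lactol
Product: 36 C6 acetate (6R) with silyl ethers at O1 and O11
Conditions: Ac2O, pyridine, DMAP (cat.), CH2Cl2, 0 °C
Reagents that add atoms: acetic anhydride, CC(=O)OC(C)=O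
Why: Acylation of the equilibrating lactol, the only free hydroxyl, should occur on the more accessible and more stable exo anomer and give the C6 acetate anti to the C5–C10 bond, as in the target.

Step 24
Reactants: 36 bis-silyl acetate
Product: 37 target
Conditions: HF·pyridine, pyridine, THF, 0 °C to rt
Reagents that add atoms: none
Why: Buffered fluoride-mediated desilylation under slightly acidic conditions removes both silyl ethers without base, so that the anomeric acetate, the enone and the 7,20-lactone (which could migrate to O1) should stay intact.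

Compound list
1 | but-3-en-2-one | C=CC(C)=O | starting material
2 | 2-(triisopropylsilyloxy)buta-1,3-diene | C=CC(=C)O[Si](C(C)C)(C(C)C)C(C)C | intermediate
3 | ethyl (E)-3-methyl-4-oxobut-2-enoate | CCOC(=O)/C=C(\C)C=O | starting material
4 | ethyl (1R,6R)-6-formyl-6-methyl-3-(triisopropylsilyloxy)cyclohex-3-ene-1-carboxylate | C1C(O[Si](C(C)C)(C(C)C)C(C)C)=CC[C@@](C)(C=O)[C@@H]1C(=O)OCC | intermediate
5 | ethyl (1R,6R)-6-(hydroxymethyl)-6-methyl-3-(triisopropylsilyloxy)cyclohex-3-ene-1-carboxylate | C1C(O[Si](C(C)C)(C(C)C)C(C)C)=CC[C@@](C)(CO)[C@@H]1C(=O)OCC | intermediate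
6 | (3aR,7aS)-3a-methyl-6-(triisopropylsilyloxy)-3a,4,7,7a-tetrahydro-2-benzofuran-1(3H)-one | C1C(O[Si](C(C)C)(C(C)C)C(C)C)=CC[C@@]2(C)COC(=O)[C@H]21 | intermediate
7 | (1S,3aR,7aS)-3a-methyl-6-(triisopropylsilyloxy)-1,3,3a,4,7,7a-hexahydro-2-benzofuran-1-ol | C1C(O[Si](C(C)C)(C(C)C)C(C)C)=CC[C@@]2(C)CO[C@H](O)[C@H]21 | intermediate
8 | (1S,3aR,7aS)-1-methoxy-3a-methyl-6-(triisopropylsilyloxy)-1,3,3a,4,7,7a-hexahydro-2-benzofuran | C1C(O[Si](C(C)C)(C(C)C)C(C)C)=CC[C@@]2(C)CO[C@H](OC)[C@H]21 | intermediate
9 | (1S,3aR,7aS)-1-methoxy-3a-methyl-3,3a,7,7a-tetrahydro-2-benzofuran-6(1H)-one | C1C(=O)C=C[C@@]2(C)CO[C@H](OC)[C@H]21 | intermediate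
10 | C10 hydroxymethylene enone | OC=C1C(=O)C=C[C@@]2(C)CO[C@H](OC)[C@H]21 | intermediate
11 | methyl acrylate | C=CC(=O)OC | starting material
12 | C10-quaternary keto aldehyde | COC(=O)CC[C@]1(C=O)C(=O)C=C[C@@]2(C)CO[C@H](OC)[C@H]21 | intermediate
13 | C20 hydroxy enone | COC(=O)CC[C@]1(CO)C(=O)C=C[C@@]2(C)CO[C@H](OC)[C@H]21 | intermediate
14 | C1,C20 diol | COC(=O)CC[C@]1(CO)[C@H](O)C=C[C@@]2(C)CO[C@H](OC)[C@H]21 | intermediate
15 | C1,C20 bis-silyl ether | COC(=O)CC[C@]1(CO[Si](C)(C)C(C)(C)C)[C@H](O[Si](C)(C)C(C)(C)C)C=C[C@@]2(C)CO[C@H](OC)[C@H]21 | intermediate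
16 | saturated bis-silyl ether | COC(=O)CC[C@]1(CO[Si](C)(C)C(C)(C)C)[C@H](O[Si](C)(C)C(C)(C)C)CC[C@@]2(C)CO[C@H](OC)[C@H]21 | intermediate
17 | C20 hydroxy ester | COC(=O)CC[C@]1(CO)[C@H](O[Si](C)(C)C(C)(C)C)CC[C@@]2(C)CO[C@H](OC)[C@H]21 | intermediate
18 | saturated 7,20-spirolactone | O=C1CC[C@]2(CO1)[C@H](O[Si](C)(C)C(C)(C)C)CC[C@@]3(C)CO[C@H](OC)[C@H]32 | intermediate
19 | cyclopent-3-ene-1-carboxylic acid | OC(=O)C1CC=CC1 | starting material
20 | cyclopent-3-en-1-ylmethanol | OCC1CC=CC1 | intermediate
21 | 4-(iodomethyl)cyclopent-1-ene | ICC1CC=CC1 | intermediate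
22 | C8-(cyclopent-3-en-1-ylmethyl) spirolactone, C8 epimers | C1(CC=CC1)CC2C[C@]3(COC2=O)[C@H](O[Si](C)(C)C(C)(C)C)CC[C@@]4(C)CO[C@H](OC)[C@H]43 | intermediate
23 | C8 phenylselenide | C1(CC=CC1)CC2([Se]c5ccccc5)C[C@]3(COC2=O)[C@H](O[Si](C)(C)C(C)(C)C)CC[C@@]4(C)CO[C@H](OC)[C@H]43 | intermediate
24 | C8 selenoxide | C1(CC=CC1)CC2([Se](=O)c5ccccc5)C[C@]3(COC2=O)[C@H](O[Si](C)(C)C(C)(C)C)CC[C@@]4(C)CO[C@H](OC)[C@H]43 | intermediate
25 | C8=C9 unsaturated spirolactone with cyclopentenylmethyl group | C1(CC=CC1)CC2=C[C@]3(COC2=O)[C@H](O[Si](C)(C)C(C)(C)C)CC[C@@]4(C)CO[C@H](OC)[C@H]43 | intermediate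
26 | ozonide of 25 | C1(CC5OOC(C1)O5)CC2=C[C@]3(COC2=O)[C@H](O[Si](C)(C)C(C)(C)C)CC[C@@]4(C)CO[C@H](OC)[C@H]43 | intermediate
27 | dialdehyde, precursor of the key step | O=CCC(CC=O)CC1=C[C@]2(COC1=O)[C@H](O[Si](C)(C)C(C)(C)C)CC[C@@]3(C)CO[C@H](OC)[C@H]32 | intermediate
28 | ring C trivalent samarium enolate | O=CC[C@@H]1C[C@@H](O[Sm](Br)Br)[C@@H]2C(C1)=C(O[Sm](Br)Br)OC[C@]23[C@H](O[Si](C)(C)C(C)(C)C)CC[C@@]4(C)CO[C@H](OC)[C@H]43 | intermediate
29 | bicyclo[3.2.1]octane 11,15-diol lactone | C1[C@H](O)[C@]23C[C@H]1C[C@@H](O)[C@H]2[C@]1(COC3=O)[C@H](O[Si](C)(C)C(C)(C)C)CC[C@@]2(C)CO[C@H](OC)[C@H]21 | intermediate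
30 | 11-hydroxy 15-ketone | C1C(=O)[C@]23C[C@H]1C[C@@H](O)[C@H]2[C@]1(COC3=O)[C@H](O[Si](C)(C)C(C)(C)C)CC[C@@]2(C)CO[C@H](OC)[C@H]21 | intermediate
31 | 1,11-bis-silyl 15-ketone | C1C(=O)[C@]23C[C@H]1C[C@@H](O[Si](C)(C)C(C)(C)C)[C@H]2[C@]1(COC3=O)[C@H](O[Si](C)(C)C(C)(C)C)CC[C@@]2(C)CO[C@H](OC)[C@H]21 | intermediate
32 | C16 dimethylaminomethyl ketone (Mannich base) | CN(C)CC1C(=O)[C@]23C[C@H]1C[C@@H](O[Si](C)(C)C(C)(C)C)[C@H]2[C@]1(COC3=O)[C@H](O[Si](C)(C)C(C)(C)C)CC[C@@]2(C)CO[C@H](OC)[C@H]21 | intermediate
33 | methiodide of 32 | C[N+](C)(C)CC1C(=O)[C@]23C[C@H]1C[C@@H](O[Si](C)(C)C(C)(C)C)[C@H]2[C@]1(COC3=O)[C@H](O[Si](C)(C)C(C)(C)C)CC[C@@]2(C)CO[C@H](OC)[C@H]21.[I-] | intermediate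
34 | 16-methylene 15-ketone methyl acetal | C=C1C(=O)[C@]23C[C@H]1C[C@@H](O[Si](C)(C)C(C)(C)C)[C@H]2[C@]1(COC3=O)[C@H](O[Si](C)(C)C(C)(C)C)CC[C@@]2(C)CO[C@H](OC)[C@H]21 | intermediate
35 | C6 lactol | C=C1C(=O)[C@]23C[C@H]1C[C@@H](O[Si](C)(C)C(C)(C)C)[C@H]2[C@]1(COC3=O)[C@H](O[Si](C)(C)C(C)(C)C)CC[C@@]2(C)CO[C@H](O)[C@H]21 | intermediate
36 | C6 acetate, bis-silyl ether | C=C1C(=O)[C@]23C[C@H]1C[C@@H](O[Si](C)(C)C(C)(C)C)[C@H]2[C@]1(COC3=O)[C@H](O[Si](C)(C)C(C)(C)C)CC[C@@]2(C)CO[C@H](OC(C)=O)[C@H]21 | intermediate
37 | target | C=C1C(=O)[C@]23C[C@H]1C[C@@H](O)[C@H]2[C@]1(COC3=O)[C@H](O)CC[C@@]2(C)CO[C@H](OC(C)=O)[C@H]21 | target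

Total step count: 24. Longest linear sequence: 22 (steps 1 to 12 and 15 to 24).

Steps most likely to fail

Step 18. Pinacol coupling between the two formyl arms, or protonation of the enolate before the aldol, may outrun the cascade, and face or arm selection may be incomplete.
- The fallback sets out from cyclopentene 25 and differentiates the arms so that only one of them can form a ketyl.
- Ozonolysis in CH2Cl2–MeOH over NaHCO3 should give the aldehyde α-methoxy hydroperoxide F1. Ac2O and Et3N dehydrate it to the aldehyde methyl ester F2, formed as both C13 epimers because either alkene carbon can end as the ester.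
- SmI2–LiBr does not reduce the ester, so the ketyl can only add to C9.
- On warming, the ester acylates the trivalent samarium enolate (Dieckmann-type closure). The C13 epimer whose ester arm sits trans to C10 should then give hydroxy ketone 30 directly, and the other epimer is removed by chromatography.
- The route is rejoined at 30, and step 19 is no longer needed.

Step 19. Discrimination between the two secondary carbinols may be insufficient, with oxidation also at C11.
- The fallback sets out from diol 29 and replaces direct oxidation by protecting-group differentiation, in which any wrongly silylated material can be desilylated and recycled.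
- Et3SiCl and imidazole at low temperature should give the 15-triethylsilyl ether F3.
- t-BuMe2SiOTf and 2,6-lutidine then give the 11-tert-butyldimethylsilyl 15-triethylsilyl bis-ether F4.
- PPTS in MeOH removes only the triethylsilyl group to give the 15-alcohol F5.
- Dess–Martin oxidation of this single free hydroxyl rejoins the route at 31.

Step 16. The selenoxide may eliminate toward C14 and place the alkene outside the ring.
- The fallback sets out from spirolactone 18 and introduces the alkene before the side chain.
- LiN(i-Pr)2 and PhSeBr give the C8 selenide F6, and m-CPBA gives the selenoxide F7. This can eliminate only into the ring, to the C8-unsubstituted unsaturated lactone F8.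
- α-Iodination (I2, pyridine, CH2Cl2) gives the C8 iodide F9.
- Iodide 21 and zinc dust in THF give (cyclopent-3-en-1-ylmethyl)zinc iodide F10.
- Negishi coupling of F9 with F10 (PdCl2(dppf), THF, rt) rejoins the route at 25.

Further compounds
F1 | step 18 | aldehyde α-methoxy hydroperoxide from 25 (epimers at C13 and at the peroxy acetal carbon) | O=CCC(CC(OC)OO)CC1=C[C@]2(COC1=O)[C@H](O[Si](C)(C)C(C)(C)C)CC[C@@]3(C)CO[C@H](OC)[C@H]32
F2 | step 18 | aldehyde methyl ester (both C13 epimers) | O=CCC(CC(=O)OC)CC1=C[C@]2(COC1=O)[C@H](O[Si](C)(C)C(C)(C)C)CC[C@@]3(C)CO[C@H](OC)[C@H]32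
F3 | step 19 | 15-triethylsilyl ether of diol 29 | C1[C@H](O[Si](CC)(CC)CC)[C@]23C[C@H]1C[C@@H](O)[C@H]2[C@]1(COC3=O)[C@H](O[Si](C)(C)C(C)(C)C)CC[C@@]2(C)CO[C@H](OC)[C@H]21
F4 | step 19 | 11-tert-butyldimethylsilyl 15-triethylsilyl bis-ether | C1[C@H](O[Si](CC)(CC)CC)[C@]23C[C@H]1C[C@@H](O[Si](C)(C)C(C)(C)C)[C@H]2[C@]1(COC3=O)[C@H](O[Si](C)(C)C(C)(C)C)CC[C@@]2(C)CO[C@H](OC)[C@H]21
F5 | step 19 | 1,11-bis-silyl 15-alcohol | C1[C@H](O)[C@]23C[C@H]1C[C@@H](O[Si](C)(C)C(C)(C)C)[C@H]2[C@]1(COC3=O)[C@H](O[Si](C)(C)C(C)(C)C)CC[C@@]2(C)CO[C@H](OC)[C@H]21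
F6 | step 16 | C8 phenylselenide of 18 (C8 epimers) | O=C1C([Se]c4ccccc4)C[C@]2(CO1)[C@H](O[Si](C)(C)C(C)(C)C)CC[C@@]3(C)CO[C@H](OC)[C@H]32
F7 | step 16 | selenoxide of F6 | O=C1C([Se](=O)c4ccccc4)C[C@]2(CO1)[C@H](O[Si](C)(C)C(C)(C)C)CC[C@@]3(C)CO[C@H](OC)[C@H]32
F8 | step 16 | C8-unsubstituted C8=C9 unsaturated spirolactone | O=C1C=C[C@]2(CO1)[C@H](O[Si](C)(C)C(C)(C)C)CC[C@@]3(C)CO[C@H](OC)[C@H]32
F9 | step 16 | C8 iodo unsaturated spirolactone | O=C1C(I)=C[C@]2(CO1)[C@H](O[Si](C)(C)C(C)(C)C)CC[C@@]3(C)CO[C@H](OC)[C@H]32
F10 | step 16 | (cyclopent-3-en-1-ylmethyl)zinc iodide | I[Zn]CC1CC=CC1
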